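**Retrosynthetic overview**

- Target: 3-[(2R)-2-acetoxypentadecyl]-2-hydroxy-5-methoxy-1,4-benzoquinone, with the side chain numbered C1′ (on the ring) to C15′ and C2′ as the acetoxy carbon. The hydroxy-methoxy-quinone is taken back to a 1,2,4,5-tetramethoxybenzene ring (CAN oxidation, then hydrolysis of the one OMe next to the side chain).
- Key disconnection C7′–C8′: Ni–H reductive hydroalkylation of the terminal C6′=C7′ alkene of an (R)-1-aryl-hept-6-en-2-yl acetate with 1-iodooctane. Neither partner is an organometallic: hydride turns C7′ into the nucleophile in situ and C8′ enters as an alkyl radical.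
- Enabling feature: C3′–C15′ is an unbranched, heteroatom-free polymethylene run, so a monosubstituted-alkene/primary-iodide union at C7′–C8′ leaves no trace. The only stereocentre (C2′) is four bonds from the alkene, and the six-membered ring travels as the reduction-inert tetramethoxyarene.
- C(ring)–C1′: 2,3,5,6-tetramethoxyphenyllithium (the arene has only one kind of ring C–H) opens (R)-2-(pent-4-enyl)oxirane at its CH2. The oxirane comes from (R)-epichlorohydrin and butenyl Grignard, which fixes C2′.
- Ring order: no carbocycle is built. The oxirane is the only ring closed (step 2) and is opened in step 3; the purchased benzene ring is oxidised last (steps 6–7).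

Key step: step 5

Assumption: the configuration at C2′ read from the given SMILES is (R); (R)-epichlorohydrin, but-3-enylmagnesium bromide (THF solution), 1,2,4,5-tetramethoxybenzene and 1-iodooctane are taken as purchasable.

**Route**

Step 1
Reactants: 1 (R)-epichlorohydrin; 2 but-3-en-1-ylmagnesium bromide
Product: 3 (R)-1-chlorohept-6-en-2-ol
Conditions: CuI (10 mol%), THF, −40 → −20 °C; aq. NH4Cl
Reagents that add atoms: none
Why: Copper-catalysed Grignard opening of the epoxide occurs by SN2 at the unsubstituted oxirane CH2, so the C–O bond at the stereocentre is untouched, C2′ keeps the configuration bought with 1, and the chloride stays as the leaving group for step 2.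

Step 2
Reactants: 3 (R)-1-chlorohept-6-en-2-ol
Product: 4 (R)-2-(pent-4-en-1-yl)oxirane
Conditions: powdered NaOH, Et2O, 0 °C → rt
Reagents that add atoms: none
Why: Intramolecular Williamson etherification (3-exo-tet) of the chlorohydrin alkoxide displaces the primary chloride without touching the stereocentre, giving the (R)-oxirane.

Step 3
Reactants: 5 1,2,4,5-tetramethoxybenzene; 4 (R)-2-(pent-4-en-1-yl)oxirane
Product: 7 (R)-1-(2,3,5,6-tetramethoxyphenyl)hept-6-en-2-ol, via tetramethoxyphenyllithium 6 (not isolated)
Conditions: n-BuLi, THF, 0 °C → rt; then BF3·OEt2, 4, −78 °C; aq. NH4Cl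
Reagents that add atoms: none
Why: Directed ortho-lithiation of 5 (its only ring C–H type, flanked by two OMe groups) gives 6, which in a BF3-promoted SN2 epoxide opening attacks the unsubstituted CH2 of 4, so the C(ring)–C1′ bond forms and the C2′–O bond keeps its (R) configuration.

Step 4
Reactants: 7 (R)-1-(2,3,5,6-tetramethoxyphenyl)hept-6-en-2-ol
Product: 8 (R)-1-(2,3,5,6-tetramethoxyphenyl)hept-6-en-2-yl acetate
Conditions: Ac2O, pyridine, DMAP (cat.), CH2Cl2, rt
Reagents that add atoms: acetic anhydride, CC(=O)OC(C)=O
Why: DMAP-catalysed O-acylation of the secondary alcohol installs the target's acetate with retention at C2′ and removes the free OH before the nickel step and the acidic end-game.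

Step 5
Reactants: 8 (R)-1-(2,3,5,6-tetramethoxyphenyl)hept-6-en-2-yl acetate; 9 1-iodooctane
Product: 10 (R)-1-(2,3,5,6-tetramethoxyphenyl)pentadecan-2-yl acetate
Conditions: NiBr2·diglyme (10 mol%), i-Pr-PyBox (12 mol%), (EtO)2MeSiH, Na2CO3, DMA, 25 °C
Reagents that add atoms: none
Why: A PyBox-ligated Ni–H, generated from the nickel halide, the silane and carbonate, should insert the monosubstituted C6′=C7′ alkene of 8 with hydride going to C6′ and nickel to the terminal C7′, while low-valent nickel abstracts iodine from 9 to give the octyl radical; radical capture gives a dialkylnickel(III) species and C(sp3)–C(sp3) reductive elimination forms the C7′–C8′ bond. The closest known reaction type is the nickel-hydride-catalysed reductive anti-Markovnikov hydroalkylation of unactivated terminal olefins with primary alkyl iodides, in which the olefin acts as an alkyl-nucleophile equivalent without a preformed organometallic. No ring is closed and no stereocentre is created; C2′ is four σ-bonds from the alkene, not acidic, and is expected to pass through unchanged. The step needs linear over branched regioselectivity, no chain-walking, and cross- over homo-coupling: the first follows from the monosubstituted alkene (nickel at the less hindered carbon), the second is expected from the tridentate PyBox ligand, which disfavours β-hydride elimination and re-insertion, and the third from the two partners being activated by different elementary steps (π-insertion for 8, halogen abstraction for 9). The acetate, the four aryl methyl ethers and the unhalogenated electron-rich ring are inert to silane and low-valent nickel, so the full C15 chain should be completed in one operation from a C7 olefin and a C8 iodide.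

Step 6
Reactants: 10 (R)-1-(2,3,5,6-tetramethoxyphenyl)pentadecan-2-yl acetate
Product: 11 (R)-1-(2,5-dimethoxy-3,6-dioxocyclohexa-1,4-dien-1-yl)pentadecan-2-yl acetate
Conditions: (NH4)2Ce(NO3)6, MeCN–H2O, 0 °C
Reagents that add atoms: water, O
Why: CAN oxidative demethylation of a para-dimethoxyarene (arene radical cation, water addition at a methoxy-bearing carbon, loss of methanol) should give the 2,5-dimethoxy-1,4-benzoquinone; both para-dimethoxy pairs of 10 lead to the same quinone by symmetry, and the acetate and C2′ are inert.

Step 7
Reactants: 11 (R)-1-(2,5-dimethoxy-3,6-dioxocyclohexa-1,4-dien-1-yl)pentadecan-2-yl acetate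
Product: 12 (R)-1-(2-hydroxy-5-methoxy-3,6-dioxocyclohexa-1,4-dien-1-yl)pentadecan-2-yl acetate
Conditions: 70% aq. HClO4, 1,4-dioxane, rt, stopped at mono-demethylation
Reagents that add atoms: water, O
Why: Acid-catalysed hydrolysis of a vinylogous methyl ester is expected to take the OMe wedged between the ring carbonyl and the side chain (twisted out of conjugation, hence the more basic and less stabilised ether oxygen) and leave the fully conjugated OMe next to the ring C–H, the regiochemical course recalled for 3-alkyl-2,5-dimethoxy-1,4-benzoquinones, giving the hydroxyquinone with the secondary acetate intact.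

**Compound list**

1 | (R)-epichlorohydrin [(R)-2-(chloromethyl)oxirane] | ClC[C@H]1CO1 | starting material
2 | but-3-en-1-ylmagnesium bromide | C=CCC[Mg]Br | starting material
3 | (R)-1-chlorohept-6-en-2-ol | ClC[C@H](O)CCCC=C | intermediate
4 | (R)-2-(pent-4-en-1-yl)oxirane | C=CCCC[C@@H]1CO1 | intermediate
5 | 1,2,4,5-tetramethoxybenzene | COc1cc(OC)c(OC)cc1OC | starting material
6 | (2,3,5,6-tetramethoxyphenyl)lithium | [Li]c1c(OC)c(OC)cc(OC)c1OC | intermediate
7 | (R)-1-(2,3,5,6-tetramethoxyphenyl)hept-6-en-2-ol | COc1cc(OC)c(OC)c(C[C@H](O)CCCC=C)c1OC | intermediate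
8 | (R)-1-(2,3,5,6-tetramethoxyphenyl)hept-6-en-2-yl acetate | COc1cc(OC)c(OC)c(C[C@H](OC(C)=O)CCCC=C)c1OC | intermediate
9 | 1-iodooctane | CCCCCCCCI | starting material
10 | (R)-1-(2,3,5,6-tetramethoxyphenyl)pentadecan-2-yl acetate | COc1cc(OC)c(OC)c(C[C@H](OC(C)=O)CCCCCCCCCCCCC)c1OC | intermediate
11 | (R)-1-(2,5-dimethoxy-3,6-dioxocyclohexa-1,4-dien-1-yl)pentadecan-2-yl acetate | COC1=CC(=O)C(OC)=C(C[C@H](OC(C)=O)CCCCCCCCCCCCC)C1=O | intermediate
12 | (R)-1-(2-hydroxy-5-methoxy-3,6-dioxocyclohexa-1,4-dien-1-yl)pentadecan-2-yl acetate | COC1=CC(=O)C(O)=C(C[C@H](OC(C)=O)CCCCCCCCCCCCC)C1=O | target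

**Step count**

Total steps: 7. Longest linear sequence: 7 (steps 1–7 from 1; compounds 2, 5 and 9 are purchased).

**Steps most likely to fail**

1. Step 7. The hydrolysis may take the wrong methoxy group or both, and the strong acid may cleave the C2′ acetate, after which the freed alcohol can cyclise onto the quinone. The fallback sets out from 10 and comes back at 12, and fixes the regiochemistry at the arene stage. BCl3 (CH2Cl2, −78 → 0 °C) should cleave one of the two symmetry-equivalent, out-of-plane methoxy groups flanking the side chain and give (R)-1-(2-hydroxy-3,5,6-trimethoxyphenyl)pentadecan-2-yl acetate F1. Acetylation (Ac2O, pyridine, DMAP) gives (R)-1-(2-acetoxy-3,5,6-trimethoxyphenyl)pentadecan-2-yl acetate F2. CAN (MeCN–H2O, 0 °C) should oxidise the one remaining para-dimethoxy pair to (R)-1-(2-acetoxy-5-methoxy-3,6-dioxocyclohexa-1,4-dien-1-yl)pentadecan-2-yl acetate F3. Brief NaHCO3 treatment in aqueous THF should then hydrolyse the quinonyl (vinylogous anhydride) acetate, which is far more labile than the secondary alkyl acetate, and give 12.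

2. Step 5. Branched coupling, chain-walking of the alkylnickel, simple reduction of the alkene or the iodide, and octyl homocoupling may erode the union. The fallback sets out from 8 and comes back at 10, and splits the event into two polar steps. Anti-Markovnikov hydroboration of 8 with 9-BBN-H (THF, rt) gives (R)-7-(9-borabicyclo[3.3.1]nonan-9-yl)-1-(2,3,5,6-tetramethoxyphenyl)heptan-2-yl acetate F4, used without isolation. An alkyl–alkyl Suzuki–Miyaura coupling with 1-bromooctane (CCCCCCCCBr; Pd(OAc)2, PCy3, K3PO4·H2O, THF, rt) then forms the same C7′–C8′ bond and gives 10.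

3. Step 3. Opening of a monosubstituted oxirane by a di-ortho-substituted aryllithium may be slow, with BF3-induced epoxide rearrangement and proton transfer competing. The fallback sets out from 5 and comes back at 7, and changes the order of bond formation. Compound 5 is lithiated to 6, transmetalated (MgBr2·OEt2, CuI cat., THF, −40 °C) and added to (S)-epichlorohydrin (ClC[C@@H]1CO1), the most electrophilic terminal epoxide, to give (S)-1-chloro-3-(2,3,5,6-tetramethoxyphenyl)propan-2-ol F5. NaOH closes it to (S)-2-(2,3,5,6-tetramethoxybenzyl)oxirane F6. Copper-catalysed opening with the unhindered Grignard 2 (CuI cat., THF, −40 °C) then makes the C3′–C4′ bond and gives 7 with the (R) configuration.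

**Further compounds**

F1 | step 7 | (R)-1-(2-hydroxy-3,5,6-trimethoxyphenyl)pentadecan-2-yl acetate | COc1cc(OC)c(OC)c(C[C@H](OC(C)=O)CCCCCCCCCCCCC)c1O
F2 | step 7 | (R)-1-(2-acetoxy-3,5,6-trimethoxyphenyl)pentadecan-2-yl acetate | COc1cc(OC)c(OC)c(C[C@H](OC(C)=O)CCCCCCCCCCCCC)c1OC(C)=O
F3 | step 7 | (R)-1-(2-acetoxy-5-methoxy-3,6-dioxocyclohexa-1,4-dien-1-yl)pentadecan-2-yl acetate | COC1=CC(=O)C(OC(C)=O)=C(C[C@H](OC(C)=O)CCCCCCCCCCCCC)C1=O
F4 | step 5 | (R)-7-(9-borabicyclo[3.3.1]nonan-9-yl)-1-(2,3,5,6-tetramethoxyphenyl)heptan-2-yl acetate | COc1cc(OC)c(OC)c(C[C@H](OC(C)=O)CCCCCB2C3CCCC2CCC3)c1OC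
F5 | step 3 | (S)-1-chloro-3-(2,3,5,6-tetramethoxyphenyl)propan-2-ol | ClC[C@@H](O)Cc1c(OC)c(OC)cc(OC)c1OC
F6 | step 3 | (S)-2-(2,3,5,6-tetramethoxybenzyl)oxirane | COc1cc(OC)c(OC)c(C[C@H]2CO2)c1OC
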